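Ring numbering used below: C1 (CMe2), C2 (CHBr), C3 (CH2), C4 (CHCl), C5 (alkylidene carbon), C6 (CHCl); side chain C7H= and C8H2Br.
Retrosynthetic cuts, in order: C8–Br with C5=C7 (back to a vinyl carbinol); C5–C7 (vinyl addition to a C5 ketone); C4–Cl and C6–Cl (back to C4–O and a C5=C6 alkene); ring bond C1–C6 together with C2–Br (bromonium cyclisation); and last C4–C5 and C2–C3 in one stroke.
Forward: a silylvinyl boronate (C5, C6), a vinyl group (C3, C4) and isobutenyl bromide (C1, C2, both methyls) are joined in one operation to the open chain C6 to C1. The only ring, the cyclohexane, then closes at C1–C6, and C7 and C8 come last.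
Enabling feature: the ethano unit C3–C4 of the cyclohexane carries its single heteroatom on C4 and lies between the sp2 ring carbon C5 and C2, which becomes vinylic once C1–C6 is opened to a prenyl group. It is therefore the image of a vinylboron unit that has taken an alkenyl group at the boron-bearing carbon and an alkenyl electrophile at CH2.
Stereochemistry: C4 comes from the chiral palladium catalyst (C–B, then C–O, inverted to C–Cl late). C2 comes from the chair of the cyclisation relative to C4, C6 from anti, trans-diaxial chlorohydrin formation, and the E alkene from the steric bias of the SN2′ bromination.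

Key step: step 2

Assumption: the antipode of the MandyPhos ligand is picked so that the R boronate 7 forms; the sense of induction has to be confirmed on the first run.

Step 1
Reactants: 1 ethynyltrimethylsilane; 2 pinacolborane
Product: 3 (Z)-2-[2-(trimethylsilyl)ethenyl]-4,4,5,5-tetramethyl-1,3,2-dioxaborolane
Conditions: [Rh(cod)Cl]2 (cat.), P(i-Pr)3, Et3N, cyclohexane, rt
Reagents that add atoms: none
Why: Rhodium-catalysed trans-hydroboration of a terminal alkyne: the alkyne rearranges to a rhodium vinylidene, so boron and hydrogen end up anti and the Z-alkenylboronate (Si and B cis) should result.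

Step 2
Reactants: 3 (Z)-2-[2-(trimethylsilyl)ethenyl]-4,4,5,5-tetramethyl-1,3,2-dioxaborolane; 4 vinylmagnesium bromide; 5 1-bromo-2-methylprop-1-ene
Product: 8 (1Z,3R)-6-methyl-1-(trimethylsilyl)hepta-1,5-dien-3-ol, via borate complex 6 (not isolated), via allylic boronate 7 (not isolated)
Conditions: 3, 4, NaOTf, THF, 0 °C to rt; then 5, Pd(OAc)2 (2 mol %), MandyPhos (2.4 mol %), THF–DMSO, 60 °C; then NaOH, H2O2, 0 °C
Reagents that add atoms: hydrogen peroxide OO
Why: Addition of 4 to the boron of 3 gives the bis(alkenyl)borate 6; oxidative addition of 5 to zerovalent palladium gives a cationic alkenyl complex of divalent palladium that binds the unsubstituted vinyl group of 6, which triggers a 1,2-metallate shift moving the silylvinyl carbon C5 from boron to C4 anti to the metal, and reductive elimination then joins C3 to C2. The reaction type is the enantioselective conjunctive cross-coupling of bis(alkenyl)borates with C(sp2) electrophiles, which is known to give alpha-chiral allylic boronates. No ring is closed, so no mode of closure applies; the step assembles the whole chain C6–C5–C4–C3–C2–C1 of the later ring from three small pieces. The only new stereocentre, C4, is set by the face of the vinyl group that the chiral bisphosphine lets the metal bind, and the oxidation of 7 goes with retention. The migrating carbon keeps its Z geometry, which the ring closure of step 4 needs. Migration has to outrun direct alkenyl transfer to palladium (the Suzuki-Miyaura pathway) and beta-hydride loss, and only the vinyl group may act as acceptor; the wide-bite-angle ligand, halide removal by NaOTf and the steric gap between the two alkenyl groups should secure this.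

Step 3
Reactants: 8 (1Z,3R)-6-methyl-1-(trimethylsilyl)hepta-1,5-dien-3-ol
Product: 9 tert-butyl(dimethyl){[(1Z,3R)-6-methyl-1-(trimethylsilyl)hepta-1,5-dien-3-yl]oxy}silane
Conditions: TBSCl, imidazole, DMF, rt
Reagents that add atoms: tert-butyldimethylsilyl chloride CC(C)(C)[Si](C)(C)Cl
Why: Imidazole-promoted silylation masks the hydroxyl group so that it cannot open the bromonium ion in step 4; no stereocentre is touched.

Step 4
Reactants: 9 tert-butyl(dimethyl){[(1Z,3R)-6-methyl-1-(trimethylsilyl)hepta-1,5-dien-3-yl]oxy}silane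
Product: 10 {[(1R,5S)-5-bromo-4,4-dimethylcyclohex-2-en-1-yl]oxy}(tert-butyl)dimethylsilane (Br and OTBS cis)
Conditions: NBS, morpholine (cat.), (CF3)2CHOH, 0 °C
Reagents that add atoms: N-bromosuccinimide O=C1CCC(=O)N1Br
Why: Bromonium-induced cation-olefin cyclisation (6-endo) terminated by a Z-vinylsilane: the trisubstituted alkene is the most electron-rich site for Br+, C6 attacks the tertiary end C1 anti to bromine through a chair with Br and OTBS both equatorial (hence cis, C2 = S), and the beta-silyl cation at C5 loses the silyl group so that the alkene ends up only at C5=C6.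

Step 5
Reactants: 10 {[(1R,5S)-5-bromo-4,4-dimethylcyclohex-2-en-1-yl]oxy}(tert-butyl)dimethylsilane
Product: 11 (1R,2R,4S,6R)-4-bromo-6-{[tert-butyl(dimethyl)silyl]oxy}-2-chloro-3,3-dimethylcyclohexan-1-ol
Conditions: trichloroisocyanuric acid (0.35 equiv), acetone–H2O, 0 °C
Reagents that add atoms: trichloroisocyanuric acid O=C1N(Cl)C(=O)N(Cl)C(=O)N1Cl; water O
Why: Chlorohydrin formation: Cl+ should add to the ring face opposite the pseudoaxial methyl group on C1, and water should open the chloronium ion at C5, the carbon away from the quaternary centre, in the trans-diaxial sense (Fürst-Plattner rule), which puts Cl on C6 trans to Br.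

Step 6
Reactants: 11 (1R,2R,4S,6R)-4-bromo-6-{[tert-butyl(dimethyl)silyl]oxy}-2-chloro-3,3-dimethylcyclohexan-1-ol
Product: 12 (2R,4S,6R)-4-bromo-6-{[tert-butyl(dimethyl)silyl]oxy}-2-chloro-3,3-dimethylcyclohexan-1-one
Conditions: Dess-Martin periodinane, CH2Cl2, 0 °C to rt
Reagents that add atoms: none
Why: Dess-Martin oxidation works without base and should turn the axial alcohol into the ketone without epimerising C4 or C6.

Step 7
Reactants: 12 (2R,4S,6R)-4-bromo-6-{[tert-butyl(dimethyl)silyl]oxy}-2-chloro-3,3-dimethylcyclohexan-1-one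
Product: 13 (2R,4S,6R)-4-bromo-2-chloro-6-hydroxy-3,3-dimethylcyclohexan-1-one
Conditions: HF·pyridine, THF, 0 °C to rt
Reagents that add atoms: none
Why: Fluoride-mediated desilylation in an acidic medium frees the C4 hydroxyl group while the base-sensitive alpha-chloro ketone and the alpha-ketol unit are left alone.

Step 8
Reactants: 13 (2R,4S,6R)-4-bromo-2-chloro-6-hydroxy-3,3-dimethylcyclohexan-1-one
Product: 15 (2R,4S,6S)-4-bromo-2,6-dichloro-3,3-dimethylcyclohexan-1-one (both Cl cis to each other, trans to Br), via keto triflate 14 (not isolated)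
Conditions: Tf2O, 2,6-lutidine, CH2Cl2, −78 °C; then n-Bu4NCl (1.0 equiv), −78 to 0 °C
Reagents that add atoms: trifluoromethanesulfonic anhydride O=S(=O)(OS(=O)(=O)C(F)(F)F)C(F)(F)F (atoms only in 14); tetrabutylammonium chloride CCCC[N+](CCCC)(CCCC)CCCC.[Cl-]
Why: SN2 displacement of an alpha-keto triflate by chloride, which is fast next to a carbonyl group, inverts C4 and places its chlorine cis to that on C6; one equivalent of chloride and low temperature limit chloride-chloride exchange.

Step 9
Reactants: 15 (2R,4S,6S)-4-bromo-2,6-dichloro-3,3-dimethylcyclohexan-1-one; 4 vinylmagnesium bromide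
Product: 16 (1S,2R,4S,6S)-4-bromo-2,6-dichloro-1-ethenyl-3,3-dimethylcyclohexan-1-ol
Conditions: 4, CeCl3 (anhydrous), THF, −78 °C; then aq NH4Cl, −78 °C
Reagents that add atoms: none
Why: Organocerium 1,2-addition: the vinylcerium reagent is nucleophilic but hardly basic and should beat enolisation; attack from the face opposite the two C–Cl bonds (polar Felkin-Anh) leaves OH cis to both chlorines, which holds back epoxide closure, and this carbinol centre is erased in step 10.

Step 10
Reactants: 16 (1S,2R,4S,6S)-4-bromo-2,6-dichloro-1-ethenyl-3,3-dimethylcyclohexan-1-ol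
Product: 17 (1S,2E,3S,5S)-5-bromo-2-(2-bromoethylidene)-1,3-dichloro-4,4-dimethylcyclohexane
Conditions: PBr3 (0.4 equiv), Et2O, −20 to 0 °C
Reagents that add atoms: phosphorus tribromide BrP(Br)Br
Why: SN2′ bromination of a tertiary vinyl carbinol (allylic transposition): bromide enters at C8 as the activated oxygen leaves C5, the two beta-chlorines disfavour ionisation, and the CH2Br group should turn toward C4, away from C6 and the gem-dimethyl carbon next to it, to give the E alkene.

Compound list
1 | ethynyltrimethylsilane | C#C[Si](C)(C)C | starting material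
2 | pinacolborane | B1OC(C)(C)C(C)(C)O1 | starting material
3 | (Z)-2-[2-(trimethylsilyl)ethenyl]-4,4,5,5-tetramethyl-1,3,2-dioxaborolane | C[Si](C)(C)/C=C\B1OC(C)(C)C(C)(C)O1 | intermediate
4 | vinylmagnesium bromide | C=C[Mg]Br | starting material
5 | 1-bromo-2-methylprop-1-ene | CC(C)=CBr | starting material
6 | bromomagnesium ethenyl[(Z)-2-(trimethylsilyl)ethenyl](pinacolato)borate | C=C[B-]1(/C=C\[Si](C)(C)C)OC(C)(C)C(C)(C)O1.[Mg+]Br | intermediate
7 | 2-[(1Z,3R)-6-methyl-1-(trimethylsilyl)hepta-1,5-dien-3-yl]-4,4,5,5-tetramethyl-1,3,2-dioxaborolane | CC(C)=CC[C@@H](B1OC(C)(C)C(C)(C)O1)/C=C\[Si](C)(C)C | intermediate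
8 | (1Z,3R)-6-methyl-1-(trimethylsilyl)hepta-1,5-dien-3-ol | CC(C)=CC[C@@H](O)/C=C\[Si](C)(C)C | intermediate
9 | tert-butyl(dimethyl){[(1Z,3R)-6-methyl-1-(trimethylsilyl)hepta-1,5-dien-3-yl]oxy}silane | CC(C)=CC[C@@H](O[Si](C)(C)C(C)(C)C)/C=C\[Si](C)(C)C | intermediate
10 | {[(1R,5S)-5-bromo-4,4-dimethylcyclohex-2-en-1-yl]oxy}(tert-butyl)dimethylsilane | CC1(C)[C@@H](Br)C[C@@H](O[Si](C)(C)C(C)(C)C)C=C1 | intermediate
11 | (1R,2R,4S,6R)-4-bromo-6-{[tert-butyl(dimethyl)silyl]oxy}-2-chloro-3,3-dimethylcyclohexan-1-ol | CC1(C)[C@@H](Br)C[C@@H](O[Si](C)(C)C(C)(C)C)[C@@H](O)[C@@H]1Cl | intermediate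
12 | (2R,4S,6R)-4-bromo-6-{[tert-butyl(dimethyl)silyl]oxy}-2-chloro-3,3-dimethylcyclohexan-1-one | CC1(C)[C@@H](Br)C[C@@H](O[Si](C)(C)C(C)(C)C)C(=O)[C@@H]1Cl | intermediate
13 | (2R,4S,6R)-4-bromo-2-chloro-6-hydroxy-3,3-dimethylcyclohexan-1-one | CC1(C)[C@@H](Br)C[C@@H](O)C(=O)[C@@H]1Cl | intermediate
14 | (1R,3R,5S)-5-bromo-3-chloro-4,4-dimethyl-2-oxocyclohexyl trifluoromethanesulfonate | CC1(C)[C@@H](Br)C[C@@H](OS(=O)(=O)C(F)(F)F)C(=O)[C@@H]1Cl | intermediate
15 | (2R,4S,6S)-4-bromo-2,6-dichloro-3,3-dimethylcyclohexan-1-one | CC1(C)[C@@H](Br)C[C@H](Cl)C(=O)[C@@H]1Cl | intermediate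
16 | (1S,2R,4S,6S)-4-bromo-2,6-dichloro-1-ethenyl-3,3-dimethylcyclohexan-1-ol | CC1(C)[C@@H](Br)C[C@H](Cl)[C@@](O)(C=C)[C@@H]1Cl | intermediate
17 | (1S,2E,3S,5S)-5-bromo-2-(2-bromoethylidene)-1,3-dichloro-4,4-dimethylcyclohexane | CC1(C)[C@@H](Br)C[C@H](Cl)/C(=C\CBr)[C@@H]1Cl | target

Total step count: 10. Longest linear sequence: 10 (steps 1 to 10).

Steps most likely to fail

Step 4. Br+ may show poor facial selectivity on the prenyl alkene, so that C2 forms as a mixture. The bromonium ion may also be captured by the silyl ether oxygen or the solvent before C6 arrives, and the vinylsilane may undergo ipso-bromodesilylation. The fallback sets C2 by a reagent and never has free Br+ next to the vinylsilane; it sets out from 9 and comes back at 10.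
- Shi epoxidation of the trisubstituted alkene (ketone antipode chosen for the R epoxide; a cis-disubstituted alkene is a poor substrate) would give the epoxy silyl ether F1.
- Li2NiBr4 would open F1 at the secondary carbon with inversion to the bromohydrin F2.
- 2,3,5,6-Tetrafluorobenzoyl chloride with DMAP would give the tertiary tetrafluorobenzoate F3.
- Me2AlOTf would ionise the ester with bromine participation to a single bromonium ion, which the vinylsilane closes to 10.

Step 5. Water may attack the chloronium ion at the wrong carbon, because the inductive pull of the C4 oxygen opposes the steric bias. Cl+ may also approach from the wrong face, or the hindered alkene may react too slowly. The fallback makes the C5 ketone first and brings in chlorine as an electrophile on an enol ether; it sets out from 10 and comes back at 12.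
- Hydroboration (BH3·THF, boron at C5, away from the quaternary carbon) and NaBO3 oxidation would give the ring alcohol F4.
- Dess-Martin oxidation would give the ketone F5.
- Soft enolisation with TMSOTf and Et3N toward the C6 methylene group avoids a free enolate, which could displace bromide and close a cyclopropane, and would give the enol silyl ether F6.
- NCS should then chlorinate C6 axially, from the face opposite the axial methyl group, to give 12.

Step 10. The two rotamers of the vinyl group may be poorly discriminated, which would give both alkene isomers, and bromide may exchange at the newly allylic C–Cl bonds. The fallback fixes the geometry with a temporary five-membered ring; it sets out from 13 and comes back at 17.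
- Ketenylidenetriphenylphosphorane (Bestmann ylide) would add the C4 hydroxyl group and close by intramolecular Wittig reaction to the fused butenolide F7, whose ring ties C8 to the C4 side of the alkene.
- DIBAL-H would open it to the ene-diol F8.
- One equivalent of CBr4 and PPh3 at low temperature (Appel reaction) would convert the primary allylic alcohol to the bromo alcohol F9.
- PPh3 with hexachloroacetone would replace the C4 hydroxyl group by chloride with inversion to give 17.

Further compounds
F1 | step 4 | tert-butyl({(1Z,3R)-4-[(2R)-3,3-dimethyloxiran-2-yl]-1-(trimethylsilyl)but-1-en-3-yl}oxy)dimethylsilane | CC1(C)O[C@@H]1C[C@@H](O[Si](C)(C)C(C)(C)C)/C=C\[Si](C)(C)C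
F2 | step 4 | (3S,5R,6Z)-3-bromo-5-{[tert-butyl(dimethyl)silyl]oxy}-2-methyl-7-(trimethylsilyl)hept-6-en-2-ol | CC(C)(O)[C@@H](Br)C[C@@H](O[Si](C)(C)C(C)(C)C)/C=C\[Si](C)(C)C
F3 | step 4 | (3S,5R,6Z)-3-bromo-5-{[tert-butyl(dimethyl)silyl]oxy}-2-methyl-7-(trimethylsilyl)hept-6-en-2-yl 2,3,5,6-tetrafluorobenzoate | CC(C)(OC(=O)c1c(F)c(F)cc(F)c1F)[C@@H](Br)C[C@@H](O[Si](C)(C)C(C)(C)C)/C=C\[Si](C)(C)C
F4 | step 5 | (1R,2R,4S)-4-bromo-2-{[tert-butyl(dimethyl)silyl]oxy}-5,5-dimethylcyclohexan-1-ol | CC1(C)[C@@H](Br)C[C@@H](O[Si](C)(C)C(C)(C)C)[C@H](O)C1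
F5 | step 5 | (2R,4S)-4-bromo-2-{[tert-butyl(dimethyl)silyl]oxy}-5,5-dimethylcyclohexan-1-one | CC1(C)[C@@H](Br)C[C@@H](O[Si](C)(C)C(C)(C)C)C(=O)C1
F6 | step 5 | {[(1R,5S)-5-bromo-4,4-dimethyl-2-[(trimethylsilyl)oxy]cyclohex-2-en-1-yl]oxy}(tert-butyl)dimethylsilane | CC1(C)[C@@H](Br)C[C@@H](O[Si](C)(C)C(C)(C)C)C(O[Si](C)(C)C)=C1
F7 | step 10 | (4S,6S,7aR)-6-bromo-4-chloro-5,5-dimethyl-5,6,7,7a-tetrahydro-1-benzofuran-2(4H)-one | CC1(C)[C@@H](Br)C[C@H]2OC(=O)C=C2[C@@H]1Cl
F8 | step 10 | (1R,2E,3S,5S)-5-bromo-3-chloro-2-(2-hydroxyethylidene)-4,4-dimethylcyclohexan-1-ol | CC1(C)[C@@H](Br)C[C@@H](O)/C(=C\CO)[C@@H]1Cl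
F9 | step 10 | (1R,2E,3S,5S)-5-bromo-2-(2-bromoethylidene)-3-chloro-4,4-dimethylcyclohexan-1-ol | CC1(C)[C@@H](Br)C[C@@H](O)/C(=C\CBr)[C@@H]1Cl
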